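The route rests on reading the C1(OH)–C2(Cl) pair of the cyclohexene ring as an opened C1–C2 oxirane, and that oxirane as the C1=C2 alkene of a cyclohexa-1,3-diene. The key step exploits that C6–O lies on the same ring face as C1–O and directly beside C1=C2: the free C6 hydroxyl carries a vanadium-bound peroxide onto that alkene, setting C1 and C2 in one operation and leaving C3=C4 untouched. Its precursor is the trans-5-silyloxy-6-hydroxy diene bearing the C7 benzoate, reached from the enzymatic cis-dihydrodiol of ethyl benzoate by inversion at C6. Chloride finally opens the vinyl epoxide at C2 with inversion.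

Key step: step 6

Remark: ring atoms keep the target numbering throughout (C1 bears C7H2, C2 is the CHCl carbon, C3=C4, C5, C6); the dioxygenase diol of ethyl benzoate is assumed to have the (5S,6R) configuration shared by this enzyme's diols of monosubstituted benzenes, and the recombinant strain is counted as a biocatalyst.

Step 1
Reactants: 1 ethyl benzoate
Product: 2 ethyl (5S,6R)-5,6-dihydroxycyclohexa-1,3-diene-1-carboxylate (both hydroxyls on one face)
Conditions: E. coli JM109(pDTG601A) whole cells expressing toluene dioxygenase, air, glucose-fed mineral medium, pH 6.8, 30 °C; EtOAc extraction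
Reagents that add atoms: dioxygen, O=O
Why: Enzymatic arene cis-dihydroxylation, in which toluene dioxygenase adds both oxygens of O2 to the ortho,meta bond of the benzoate ester from one face, sets C5 and C6 together and is a known biotransformation of benzoate esters.

Step 2
Reactants: 2 ethyl (5S,6R)-5,6-dihydroxycyclohexa-1,3-diene-1-carboxylate; 3 tert-butyldimethylsilyl chloride
Product: 4 ethyl (5S,6R)-5-[(tert-butyldimethylsilyl)oxy]-6-hydroxycyclohexa-1,3-diene-1-carboxylate
Conditions: TBSCl (1.05 equiv), imidazole, DMF, −20 → 0 °C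
Reagents that add atoms: tert-butyldimethylsilyl chloride (3), CC(C)(C)[Si](C)(C)Cl
Why: Regioselective silyl ether formation should occur at the C5 hydroxyl, because the C6 hydroxyl is flanked by the ester-bearing C1 and hydrogen-bonded to the carbonyl, as is usual for the distal hydroxyl of arene cis-dihydrodiols.

Step 3
Reactants: 4 ethyl (5S,6R)-5-[(tert-butyldimethylsilyl)oxy]-6-hydroxycyclohexa-1,3-diene-1-carboxylate; 5 chloroacetic acid
Product: 6 ethyl (5S,6S)-5-[(tert-butyldimethylsilyl)oxy]-6-(2-chloroacetoxy)cyclohexa-1,3-diene-1-carboxylate (C5–O and C6–O now trans)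
Conditions: ClCH2CO2H (3 equiv), PPh3 (2 equiv), DIAD (2 equiv), toluene, −30 → 0 °C
Reagents that add atoms: chloroacetic acid (5), OC(=O)CCl
Why: In this Mitsunobu reaction chloroacetate displaces the C6 alkoxyphosphonium in an SN2 sense from the face opposite to the departing oxygen, which inverts C6, while the excess of the acidic pronucleophile keeps the medium non-basic and the ester-deactivated diene resists ionisation.

Step 4
Reactants: 6 ethyl (5S,6S)-5-[(tert-butyldimethylsilyl)oxy]-6-(2-chloroacetoxy)cyclohexa-1,3-diene-1-carboxylate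
Product: 7 [(5S,6S)-5-[(tert-butyldimethylsilyl)oxy]-6-hydroxycyclohexa-1,3-dien-1-yl]methanol
Conditions: i-Bu2AlH (5.5 equiv), CH2Cl2, −78 → −40 °C; aq. potassium sodium tartrate
Reagents that add atoms: none
Why: Hydride reduction of esters with i-Bu2AlH should take the conjugated ethyl ester to the C7 allylic alcohol in the 1,2-sense and cleave the chloroacetate in the same pot, without touching a stereocentre and without acid or base that would aromatise the diene.

Step 5
Reactants: 7 [(5S,6S)-5-[(tert-butyldimethylsilyl)oxy]-6-hydroxycyclohexa-1,3-dien-1-yl]methanol; 8 benzoyl chloride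
Product: 9 [(5S,6S)-5-[(tert-butyldimethylsilyl)oxy]-6-hydroxycyclohexa-1,3-dien-1-yl]methyl benzoate
Conditions: BzCl (1.05 equiv), 2,4,6-collidine, CH2Cl2, −78 → −40 °C
Reagents that add atoms: benzoyl chloride (8), O=C(Cl)c1ccccc1
Why: Chemoselective acylation should benzoylate the primary allylic C7 hydroxyl far faster than the pseudoaxial secondary C6 hydroxyl wedged between C1 and C5–OSi, so that the directing hydroxyl stays free.

Step 6
Reactants: 9 [(5S,6S)-5-[(tert-butyldimethylsilyl)oxy]-6-hydroxycyclohexa-1,3-dien-1-yl]methyl benzoate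
Product: 10 [(1R,2S,5S,6R)-5-[(tert-butyldimethylsilyl)oxy]-1,2-epoxy-6-hydroxycyclohex-3-en-1-yl]methyl benzoate (oxirane oxygen cis to C6–OH, trans to C5–OSi)
Conditions: VO(acac)2 (5 mol%), t-BuOOH (in decane, 1.2 equiv), CH2Cl2, 0 °C; aq. Na2S2O3/NaHCO3 quench
Reagents that add atoms: tert-butyl hydroperoxide, CC(C)(C)OO
Why: VO(acac)2 is oxidised by t-BuOOH to a pentavalent vanadium alkoxide that holds the C6 oxygen of 9 and an η2-bound tert-butylperoxide on the same metal, and the peroxide oxygen is passed intramolecularly to the adjacent C1=C2 π bond, forming C1–O and C2–O together. The closest known reaction type is the vanadium-catalysed, hydroxyl-directed syn epoxidation of cyclohex-2-en-1-ols. The oxirane is closed by a concerted suprafacial oxygen-atom transfer across C1=C2, a [2+1] addition and not a stepwise displacement. C1 and C2 are set together by the existing C6 stereocentre, because the tethered oxidant can reach only the alkene face that carries C6–O, so the oxirane oxygen ends cis to C6–OH and C7 on the opposite face. The step needs site selectivity, which should follow because C1=C2 is trisubstituted and allylic to the only free hydroxyl whereas C3=C4 is disubstituted, merely homoallylic to it and flanked by the silyl ether. It also needs epoxidation to win over alcohol oxidation, which the pseudoaxial C6–OH enforced by allylic strain with the C1 substituent favours, and the near-stoichiometric oxidant at 0 °C with a non-acidic quench should spare the diene from aromatisation and the vinyl epoxide from opening.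

Step 7
Reactants: 10 [(1R,2S,5S,6R)-5-[(tert-butyldimethylsilyl)oxy]-1,2-epoxy-6-hydroxycyclohex-3-en-1-yl]methyl benzoate; 8 benzoyl chloride
Product: 11 [(1S,2S,5S,6R)-6-(benzoyloxy)-5-[(tert-butyldimethylsilyl)oxy]-1,2-epoxycyclohex-3-en-1-yl]methyl benzoate (same spatial arrangement as 10; the C1 descriptor changes by priority only)
Conditions: BzCl (1.5 equiv), pyridine, DMAP (cat.), CH2Cl2, 0 °C
Reagents that add atoms: benzoyl chloride (8), O=C(Cl)c1ccccc1
Why: Acylation of the secondary C6 alcohol with benzoyl chloride under nucleophilic catalysis by DMAP should leave the oxirane, the silyl ether and the C7 benzoate untouched in the cold basic medium and affects no stereocentre.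

Step 8
Reactants: 11 [(1S,2S,5S,6R)-6-(benzoyloxy)-5-[(tert-butyldimethylsilyl)oxy]-1,2-epoxycyclohex-3-en-1-yl]methyl benzoate
Product: 13 [(1R,2R,5S,6R)-6-(benzoyloxy)-2-chloro-1,5-dihydroxycyclohex-3-en-1-yl]methyl benzoate, via silylated chlorohydrin 12 (not isolated)
Conditions: HCl (4 M in 1,4-dioxane, 3 equiv), CH2Cl2, −20 → 0 °C; then MeOH, 0 °C → rt
Reagents that add atoms: hydrogen chloride, Cl
Why: Acid-mediated opening of a vinyl epoxide by chloride should occur at the allylic C2 from the face opposite to the oxirane oxygen (SN2, inversion at C2, C1–O retained as the tertiary hydroxyl), with the C5 silyl ether shielding C4 on that face against conjugate attack, after which acid methanolysis of the silyl ether frees C5–OH.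

Compound list
1 | ethyl benzoate | CCOC(=O)c1ccccc1 | starting material
2 | ethyl (5S,6R)-5,6-dihydroxycyclohexa-1,3-diene-1-carboxylate | CCOC(=O)C1=CC=C[C@H](O)[C@@H]1O | intermediate
3 | tert-butyldimethylsilyl chloride | CC(C)(C)[Si](C)(C)Cl | starting material
4 | ethyl (5S,6R)-5-[(tert-butyldimethylsilyl)oxy]-6-hydroxycyclohexa-1,3-diene-1-carboxylate | CCOC(=O)C1=CC=C[C@H](O[Si](C)(C)C(C)(C)C)[C@@H]1O | intermediate
5 | chloroacetic acid | OC(=O)CCl | starting material
6 | ethyl (5S,6S)-5-[(tert-butyldimethylsilyl)oxy]-6-(2-chloroacetoxy)cyclohexa-1,3-diene-1-carboxylate | CCOC(=O)C1=CC=C[C@H](O[Si](C)(C)C(C)(C)C)[C@H]1OC(=O)CCl | intermediate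
7 | [(5S,6S)-5-[(tert-butyldimethylsilyl)oxy]-6-hydroxycyclohexa-1,3-dien-1-yl]methanol | OCC1=CC=C[C@H](O[Si](C)(C)C(C)(C)C)[C@H]1O | intermediate
8 | benzoyl chloride | O=C(Cl)c1ccccc1 | starting material
9 | [(5S,6S)-5-[(tert-butyldimethylsilyl)oxy]-6-hydroxycyclohexa-1,3-dien-1-yl]methyl benzoate (key-step precursor) | O=C(OCC1=CC=C[C@H](O[Si](C)(C)C(C)(C)C)[C@H]1O)c1ccccc1 | intermediate
10 | [(1R,2S,5S,6R)-5-[(tert-butyldimethylsilyl)oxy]-1,2-epoxy-6-hydroxycyclohex-3-en-1-yl]methyl benzoate (key-step product) | O=C(OC[C@]12O[C@H]1C=C[C@H](O[Si](C)(C)C(C)(C)C)[C@H]2O)c1ccccc1 | intermediate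
11 | [(1S,2S,5S,6R)-6-(benzoyloxy)-5-[(tert-butyldimethylsilyl)oxy]-1,2-epoxycyclohex-3-en-1-yl]methyl benzoate | O=C(OC[C@]12O[C@H]1C=C[C@H](O[Si](C)(C)C(C)(C)C)[C@H]2OC(=O)c1ccccc1)c1ccccc1 | intermediate
12 | [(1R,2R,5S,6R)-6-(benzoyloxy)-5-[(tert-butyldimethylsilyl)oxy]-2-chloro-1-hydroxycyclohex-3-en-1-yl]methyl benzoate (not isolated) | O=C(OC[C@]1(O)[C@H](Cl)C=C[C@H](O[Si](C)(C)C(C)(C)C)[C@H]1OC(=O)c1ccccc1)c1ccccc1 | intermediate
13 | [(1R,2R,5S,6R)-6-(benzoyloxy)-2-chloro-1,5-dihydroxycyclohex-3-en-1-yl]methyl benzoate | O=C(OC[C@]1(O)[C@H](Cl)C=C[C@H](O)[C@H]1OC(=O)c1ccccc1)c1ccccc1 | target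

Total step count: 8
Longest linear sequence: 8 steps (1 → 13)

Steps most likely to fail

1. Step 3 (inversion at C6 on the intact diene). The activated C6 oxygen may leave together with the antiperiplanar H5, so that the ring aromatises, or the carboxylate may enter at C2 with allylic shift instead of at C6. The fallback sets out from 4 and comes back at 7; it takes C3=C4 out before the inversion and restores it afterwards. Diimide generated from KO2C–N=N–CO2K and AcOH in MeOH at 0 °C should saturate only the disubstituted C3=C4 bond of 4 and give ethyl (5S,6R)-5-[(tert-butyldimethylsilyl)oxy]-6-hydroxycyclohex-1-ene-1-carboxylate F1, a cyclohexenol that cannot aromatise. Mitsunobu inversion with benzoic acid (PPh3, DIAD, THF, 0 °C) should then give ethyl (5S,6S)-6-(benzoyloxy)-5-[(tert-butyldimethylsilyl)oxy]cyclohex-1-ene-1-carboxylate F2. Wohl–Ziegler bromination (NBS, AIBN, PhCF3, 80 °C) at the γ-methylene C3 should give ethyl (5S,6S)-6-(benzoyloxy)-3-bromo-5-[(tert-butyldimethylsilyl)oxy]cyclohex-1-ene-1-carboxylate F3 as C3 epimers. Dehydrobromination (Li2CO3, LiBr, DMF, 60 °C) should restore C3=C4 in ethyl (5S,6S)-6-(benzoyloxy)-5-[(tert-butyldimethylsilyl)oxy]cyclohexa-1,3-diene-1-carboxylate F4, and i-Bu2AlH (CH2Cl2, −78 °C) reduces both ester groups of F4 to give 7.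

2. Step 6 (directed epoxidation). The C6 carbinol may be oxidised to the dienone and the ring lost to a phenol, the dienol may ionise on the Lewis-acidic metal, oxygen transfer may leak to C3=C4 by homoallylic delivery, or the vinyl epoxide may open on the catalyst. The fallback sets out from 9 and comes back at 11; it gives up hydroxyl direction and builds the same oxirane from an endoperoxide. Benzoylation of 9 (BzCl, pyridine, DMAP, 0 °C) should give [(5S,6S)-6-(benzoyloxy)-5-[(tert-butyldimethylsilyl)oxy]cyclohexa-1,3-dien-1-yl]methyl benzoate F5. Sensitised photo-oxygenation (O2, tetraphenylporphyrin, hν, CH2Cl2, −30 °C) adds singlet oxygen across C1 and C4 in a [4+2] sense, expected mainly on the face away from the bulky pseudoaxial C5 silyl ether, that is the C6–O face, to give the C1–C4 endoperoxide F6. P(OMe)3 (CH2Cl2, 0 °C) should attack the less hindered peroxide oxygen on C4, and the C1 alkoxide then closes onto C2 with allylic shift, which gives 11 with the oxirane on the face of the former peroxide bridge. Both operations are known reaction types for trans-5,6-diacyloxycyclohexa-1,3-dienes.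

3. Step 8 (chloride opening and desilylation in one pot). Chloride may be captured at C4 (conjugate opening), the C7 benzoate carbonyl may participate at C2 from the lower face, or an acyl group may migrate or the allylic chloride ionise while the silyl ether is methanolysed. The fallback sets out from 11 and comes back at 13; it separates the two events and avoids protic acid in the opening. HF·pyridine in THF/pyridine at 0 °C should remove the silyl group to give [(1S,2S,5S,6R)-6-(benzoyloxy)-1,2-epoxy-5-hydroxycyclohex-3-en-1-yl]methyl benzoate F7, and Li2CuCl4 in THF at room temperature should then deliver chloride to the allylic C2 of the metal-activated oxirane with inversion to give 13.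

Further compounds
F1 | step 3 | ethyl (5S,6R)-5-[(tert-butyldimethylsilyl)oxy]-6-hydroxycyclohex-1-ene-1-carboxylate | CCOC(=O)C1=CCC[C@H](O[Si](C)(C)C(C)(C)C)[C@@H]1O
F2 | step 3 | ethyl (5S,6S)-6-(benzoyloxy)-5-[(tert-butyldimethylsilyl)oxy]cyclohex-1-ene-1-carboxylate | CCOC(=O)C1=CCC[C@H](O[Si](C)(C)C(C)(C)C)[C@H]1OC(=O)c1ccccc1
F3 | step 3 | ethyl (5S,6S)-6-(benzoyloxy)-3-bromo-5-[(tert-butyldimethylsilyl)oxy]cyclohex-1-ene-1-carboxylate (C3 epimers) | CCOC(=O)C1=CC(Br)C[C@H](O[Si](C)(C)C(C)(C)C)[C@H]1OC(=O)c1ccccc1
F4 | step 3 | ethyl (5S,6S)-6-(benzoyloxy)-5-[(tert-butyldimethylsilyl)oxy]cyclohexa-1,3-diene-1-carboxylate | CCOC(=O)C1=CC=C[C@H](O[Si](C)(C)C(C)(C)C)[C@H]1OC(=O)c1ccccc1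
F5 | step 6 | [(5S,6S)-6-(benzoyloxy)-5-[(tert-butyldimethylsilyl)oxy]cyclohexa-1,3-dien-1-yl]methyl benzoate | O=C(OCC1=CC=C[C@H](O[Si](C)(C)C(C)(C)C)[C@H]1OC(=O)c1ccccc1)c1ccccc1
F6 | step 6 | C1–C4 endoperoxide of F5 (2,3-dioxabicyclo[2.2.2]oct-5-ene, O–O bridge on the C6–O face) | O=C(OC[C@]12OO[C@H](C=C1)[C@H](O[Si](C)(C)C(C)(C)C)[C@H]2OC(=O)c1ccccc1)c1ccccc1
F7 | step 8 | [(1S,2S,5S,6R)-6-(benzoyloxy)-1,2-epoxy-5-hydroxycyclohex-3-en-1-yl]methyl benzoate | O=C(OC[C@]12O[C@H]1C=C[C@H](O)[C@H]2OC(=O)c1ccccc1)c1ccccc1
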